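A direct plan would brominate syringaldehyde A1 to 2-bromo-4-hydroxy-3,5-dimethoxybenzaldehyde A2, exchange the bromide for methoxide with CuCl/NaOMe to give 4-hydroxy-2,3,5-trimethoxybenzaldehyde A3, benzylate it to 4-(benzyloxy)-2,3,5-trimethoxybenzaldehyde A4, condense A4 with 1-[2-(benzyloxy)-6-hydroxy-4-methoxyphenyl]ethan-1-one A5 to chalcone A6, close and dehydrogenate ring C with I2 in hot DMSO to dibenzyl flavone A7, and hydrogenolyse both benzyl ethers. Its weakest steps would be:
- the copper-mediated methoxylation of A2, because hot methoxide must displace a bromide wedged between a formyl and a methoxy group, and protodebromination competes;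
- the iodine/DMSO oxidative ring closure of A6, because it would run at 130 °C on the most advanced intermediate, where HI can iodinate ring A or cleave the peri benzyl ether;
- the final hydrogenolysis of A7, which would end three protecting-group steps that add no skeleton and could reduce the C2=C3 bond of the finished flavone.

The retrosynthesis cuts ring A, not ring C: C4a–C5, C5–C6 and C7–C8 are cut and C8–C8a is traced to a Wolff 1,2-shift, leaving a 6-aryl-4-pyranone with a diazoacetyl group on the future C8a, plus methoxyacetylene (C6, C7 and the 7-OMe).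
Ring B comes from 1,2,4-trimethoxybenzene (C–H lithiation/oxidation, then para-acylation), ring C is closed second from a 1,3,5-tricarbonyl chain, and ring A is built last by a Danheiser benzannulation.
The enabling feature is that ring A is a resorcinol monoether fused at C4a–C8a: C5–OH and C7–OMe are meta and C6 and C8 are CH, which is what a vinylketene (ketene carbon becomes C5–OH) and a 1-alkoxyalkyne deliver.
No aryl bromide is methoxylated, no chalcone is formed or oxidised, and nothing is hydrogenated; the one mask is a carbonate installed during acid activation and lost in the work-up of the key step.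

Key step: step 7

Remark: methoxyacetylene is assumed not to be reliably purchasable, so it is prepared (step 6) and used at once as a cold solution.

Step 1
Reactants: 1 1,2,4-trimethoxybenzene
Product: 4 2,3,6-trimethoxyphenol, via aryllithium 2 (not isolated), via dimethyl arylboronate 3 (not isolated)
Conditions: n-BuLi (1.1 equiv), THF, 0 °C to rt, 2 h; B(OMe)3 (1.5 equiv), −78 °C to rt; AcOH, 30% aq H2O2, 0 °C to rt
Reagents that add atoms: hydrogen peroxide, OO
Why: Directed ortho-metalation removes the C3–H flanked by the 2- and 4-methoxy groups (the most acidic, doubly coordinated site), and borylation followed by boronate oxidation should place the hydroxyl between two methoxy groups, as the 4'-OH of ring B requires.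

Step 2
Reactants: 4 2,3,6-trimethoxyphenol
Product: 6 1-(4-hydroxy-2,3,5-trimethoxyphenyl)ethan-1-one, via aryl acetate 5 (not isolated)
Conditions: Ac2O (1.05 equiv), MeSO3H, 0 °C then 50 °C, 3 h; ice water
Reagents that add atoms: acetic anhydride, CC(=O)OC(C)=O
Why: O-Acetylation and acid-mediated Fries rearrangement (Friedel–Crafts acylation): both positions ortho to the hydroxyl are blocked by methoxy groups, so the acylium should enter para to the hydroxyl, favoured over C5 because the 2-methoxy group para to C5 is flanked on both sides and twisted out of conjugation.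

Step 3
Reactants: 6 1-(4-hydroxy-2,3,5-trimethoxyphenyl)ethan-1-one
Product: 7 1-(4-hydroxy-2,3,5-trimethoxyphenyl)butane-1,3-dione
Conditions: NaH (4 equiv), EtOAc (6 equiv), THF, reflux, 4 h; 1 M HCl
Reagents that add atoms: ethyl acetate, CCOC(C)=O
Why: Crossed Claisen condensation of the methyl ketone enolate with ethyl acetate, driven by formation of the β-diketonate; the phenoxide is a spectator and needs no protection.

Step 4
Reactants: 7 1-(4-hydroxy-2,3,5-trimethoxyphenyl)butane-1,3-dione
Product: 10 6-(4-hydroxy-2,3,5-trimethoxyphenyl)-4-oxo-4H-pyran-2-carboxylic acid, via triketo ester 8 (not isolated), via pyranone ethyl ester 9 (not isolated)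
Conditions: diethyl oxalate (1.5 equiv), NaOEt (3.5 equiv), EtOH, rt to 50 °C, 6 h; then conc. HCl/AcOH (1:2), 100 °C, 3 h
Reagents that add atoms: diethyl oxalate, CCOC(=O)C(=O)OCC; water, O
Why: Claisen condensation with non-enolisable diethyl oxalate under thermodynamic control acylates the terminal methyl (as in the chelidonic acid synthesis), and acid-catalysed cyclodehydration of the 1,3,5-tricarbonyl chain closes ring C as the 4-pyranone (enol oxygen onto the C2 keto group, then loss of water) with concurrent ester hydrolysis.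

Step 5
Reactants: 10 6-(4-hydroxy-2,3,5-trimethoxyphenyl)-4-oxo-4H-pyran-2-carboxylic acid
Product: 12 4-[6-(2-diazoacetyl)-4-oxo-4H-pyran-2-yl]-2,3,6-trimethoxyphenyl ethyl carbonate, via mixed carbonic anhydride 11 (not isolated)
Conditions: ClCO2Et (2.3 equiv), Et3N (2.5 equiv), THF, −15 °C, 1 h; filter; CH2N2 (ca. 4 equiv, Et2O), 0 °C to rt, 4 h; N2 purge
Reagents that add atoms: ethyl chloroformate, CCOC(=O)Cl; diazomethane, C=[N+]=[N-]
Why: Ethyl chloroformate activates the acid as a mixed carbonic anhydride and caps the phenol as a carbonate in the same operation, so that C-acylation of diazomethane (first stage of the Arndt–Eistert sequence) should give the α-diazo ketone without O-methylation of the phenol.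

Step 6
Reactants: 13 2-chloro-1,1-dimethoxyethane
Product: 16 methoxyacetylene, via chlorovinyl ether 14 (not isolated), via sodium methoxyethynide 15 (not isolated)
Conditions: NaNH2 (3 equiv), liq. NH3, −33 °C; evaporate NH3; sat. aq NaCl, −20 °C; distil into cold ClCH2CH2Cl
Reagents that add atoms: none
Why: Twofold base-induced elimination (methanol, then HCl) with NaNH2 in liquid ammonia is the standard preparation of 1-alkoxyalkynes from chloroacetaldehyde acetals; the acetylide is protonated on aqueous quench.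

Step 7
Reactants: 12 4-[6-(2-diazoacetyl)-4-oxo-4H-pyran-2-yl]-2,3,6-trimethoxyphenyl ethyl carbonate; 16 methoxyacetylene
Product: 22 5-hydroxy-2-(4-hydroxy-2,3,5-trimethoxyphenyl)-7-methoxy-4H-chromen-4-one, via ketene 17 (not isolated), via cyclobutenone 18 (not isolated), via dienylketene 19 (not isolated), via dienone 20 (not isolated), via flavone carbonate 21 (not isolated)
Conditions: 16 (3 equiv), ClCH2CH2Cl, hν (450 nm LEDs), rt, sealed tube; then 80 °C, 3 h; then K2CO3 (2 equiv), MeOH, rt, 1 h; 1 M HCl
Reagents that add atoms: none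
Why: Photochemical Wolff rearrangement of 12 (1,2-shift of the pyranonyl group, forming C8–C8a) gives pyranonylketene 17, which undergoes [2+2] cycloaddition with ynol ether 16 to cyclobutenone 18; on heating, 18 opens by 4π electrocyclisation to dienylketene 19, whose ketene carbon closes onto C3 of the pyranone by 6π electrocyclisation (forming C4a–C5 of ring A), and enolisation of dienone 20 delivers the phenol. The closest known reaction type is the Danheiser benzannulation in its α-diazo ketone variant, in which alkenyl, aryl and heteroaryl diazo ketones combine with alkoxy- or siloxyacetylenes to give resorcinol monoethers. Ring A is the only ring closed, in a 6π electrocyclic mode with the pyranone C2=C3 bond as the terminal two-carbon unit, and it is born at the aromatic oxidation level; the sp3 centres of 18 and 20 are transient and no stereocentre remains. The regiochemistry follows from the polarisation of the partners: the nucleophilic CH terminus of 16 bonds to the ketene carbonyl carbon, so the methoxy group ends on C7, meta to the C5 hydroxyl that derives from the ketene carbonyl, and ring closure can only occur at pyranone C3 because the other neighbour of the attachment carbon is the ring oxygen. Chemoselectivity should be secured by exciting at 450 nm, where the diazo ketone but not the arylpyranone is expected to absorb, and by the carbonate, which keeps the 4'-oxygen from acylation by 17 or 19. Methanolysis with K2CO3 then removes the carbonate, and any aryl ester formed from a ketene, in the same flask, while the chelated 5-OH is untouched.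

**Compound list**
1 | 1,2,4-trimethoxybenzene | COc1ccc(OC)c(OC)c1 | starting material
2 | (2,3,6-trimethoxyphenyl)lithium | [Li]c1c(OC)ccc(OC)c1OC | intermediate
3 | dimethyl (2,3,6-trimethoxyphenyl)boronate | COB(OC)c1c(OC)ccc(OC)c1OC | intermediate
4 | 2,3,6-trimethoxyphenol | Oc1c(OC)ccc(OC)c1OC | intermediate
5 | 2,3,6-trimethoxyphenyl acetate | CC(=O)Oc1c(OC)ccc(OC)c1OC | intermediate
6 | 1-(4-hydroxy-2,3,5-trimethoxyphenyl)ethan-1-one | CC(=O)c1cc(OC)c(O)c(OC)c1OC | intermediate
7 | 1-(4-hydroxy-2,3,5-trimethoxyphenyl)butane-1,3-dione | CC(=O)CC(=O)c1cc(OC)c(O)c(OC)c1OC | intermediate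
8 | ethyl 6-(4-hydroxy-2,3,5-trimethoxyphenyl)-2,4,6-trioxohexanoate | CCOC(=O)C(=O)CC(=O)CC(=O)c1cc(OC)c(O)c(OC)c1OC | intermediate
9 | ethyl 6-(4-hydroxy-2,3,5-trimethoxyphenyl)-4-oxo-4H-pyran-2-carboxylate | CCOC(=O)c1cc(=O)cc(-c2cc(OC)c(O)c(OC)c2OC)o1 | intermediate
10 | 6-(4-hydroxy-2,3,5-trimethoxyphenyl)-4-oxo-4H-pyran-2-carboxylic acid | OC(=O)c1cc(=O)cc(-c2cc(OC)c(O)c(OC)c2OC)o1 | intermediate
11 | ethoxycarbonyl 6-{4-[(ethoxycarbonyl)oxy]-2,3,5-trimethoxyphenyl}-4-oxo-4H-pyran-2-carboxylate (mixed carbonic anhydride) | CCOC(=O)OC(=O)c1cc(=O)cc(-c2cc(OC)c(OC(=O)OCC)c(OC)c2OC)o1 | intermediate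
12 | 4-[6-(2-diazoacetyl)-4-oxo-4H-pyran-2-yl]-2,3,6-trimethoxyphenyl ethyl carbonate | CCOC(=O)Oc1c(OC)cc(-c2cc(=O)cc(C(=O)C=[N+]=[N-])o2)c(OC)c1OC | intermediate
13 | 2-chloro-1,1-dimethoxyethane (chloroacetaldehyde dimethyl acetal) | COC(CCl)OC | starting material
14 | 1-chloro-2-methoxyethene (E/Z mixture) | COC=CCl | intermediate
15 | sodium methoxyethynide | [Na+].[C-]#COC | intermediate
16 | methoxyacetylene (methoxyethyne) | COC#C | intermediate
17 | ethyl 2,3,6-trimethoxy-4-[4-oxo-6-(2-oxoethenyl)-4H-pyran-2-yl]phenyl carbonate (ketene) | CCOC(=O)Oc1c(OC)cc(-c2cc(=O)cc(C=C=O)o2)c(OC)c1OC | intermediate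
18 | ethyl 2,3,6-trimethoxy-4-[6-(2-methoxy-4-oxocyclobut-2-en-1-yl)-4-oxo-4H-pyran-2-yl]phenyl carbonate (racemic) | CCOC(=O)Oc1c(OC)cc(-c2cc(=O)cc(C3C(OC)=CC3=O)o2)c(OC)c1OC | intermediate
19 | ethyl 2,3,6-trimethoxy-4-{6-[(1E)-2-methoxy-4-oxobuta-1,3-dien-1-yl]-4-oxo-4H-pyran-2-yl}phenyl carbonate (dienylketene) | CCOC(=O)Oc1c(OC)cc(-c2cc(=O)cc(/C=C(OC)\C=C=O)o2)c(OC)c1OC | intermediate
20 | ethyl 2,3,6-trimethoxy-4-(7-methoxy-4,5-dioxo-4a,5-dihydro-4H-chromen-2-yl)phenyl carbonate (racemic keto tautomer) | CCOC(=O)Oc1c(OC)cc(C2=CC(=O)C3C(=O)C=C(OC)C=C3O2)c(OC)c1OC | intermediate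
21 | ethyl 4-(5-hydroxy-7-methoxy-4-oxo-4H-chromen-2-yl)-2,3,6-trimethoxyphenyl carbonate | CCOC(=O)Oc1c(OC)cc(-c2cc(=O)c3c(O)cc(OC)cc3o2)c(OC)c1OC | intermediate
22 | 5-hydroxy-2-(4-hydroxy-2,3,5-trimethoxyphenyl)-7-methoxy-4H-chromen-4-one (5,4'-dihydroxy-7,2',3',5'-tetramethoxyflavone) | COc1cc(O)c2c(=O)cc(-c3cc(OC)c(O)c(OC)c3OC)oc2c1 | target

Total step count: 7. Longest linear sequence: 6 (steps 1, 2, 3, 4, 5, 7); step 6 prepares the alkyne partner.

Steps most likely to fail:

1. Step 7. The arylpyranone chromophore could undergo its own photoreactions, or the 6π electrocyclisation onto pyranone C3 could be slow, so that the cyclobutenone stalls or the dienylketene is diverted into oligomers and esters. The fallback sets out from 6 and returns at 22. Claisen condensation of 6 with diethyl carbonate (NaH, THF, reflux) would give ethyl 3-(4-hydroxy-2,3,5-trimethoxyphenyl)-3-oxopropanoate F1. Thermal condensation of F1 with commercial 5-methoxyresorcinol (neat, 240 °C, Mentzer pyrone synthesis) would give 22 directly. The regioisomeric 7-hydroxy-2-(4-hydroxy-2,3,5-trimethoxyphenyl)-5-methoxy-4H-chromen-4-one F2 may accompany it; it lacks the chelated 5-OH and should be separable by chromatography.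

2. Step 5. Diazomethane could attack the carbonate carbonyl of the mixed anhydride, add as a dipole to the electron-poor pyranone double bond, or O-methylate the phenol if carbonate formation is incomplete. The fallback sets out from 7 and returns at 12. Claisen condensation of 7 with ethyl 2,2-diethoxypropanoate (NaH, THF) at the terminal methyl would give 6,6-diethoxy-1-(4-hydroxy-2,3,5-trimethoxyphenyl)heptane-1,3,5-trione F3. Hot aqueous HCl/AcOH would cyclise it and unmask the ketone to give 2-acetyl-6-(4-hydroxy-2,3,5-trimethoxyphenyl)-4H-pyran-4-one F4. Detrifluoroacetylative diazo transfer would pass through 4,4,4-trifluoro-1-[6-(4-hydroxy-2,3,5-trimethoxyphenyl)-4-oxo-4H-pyran-2-yl]butane-1,3-dione F5 (LiN(SiMe3)2, CF3CO2CH2CF3, THF, −78 °C) and, with MsN3, Et3N and H2O in MeCN, give 2-(2-diazoacetyl)-6-(4-hydroxy-2,3,5-trimethoxyphenyl)-4H-pyran-4-one F6. ClCO2Et/Et3N would then cap the phenol to give 12.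

3. Step 2. Acylation could occur para to the 2-methoxy group instead of para to the hydroxyl, or the acid could cleave a methyl ether. The fallback sets out from 4 and returns at 6. NBS (MeCN, 0 °C) should brominate the free phenol para to the hydroxyl to give 4-bromo-2,3,6-trimethoxyphenol F7. Heck coupling with butyl vinyl ether at its internal carbon (Pd(OAc)2, 1,3-bis(diphenylphosphino)propane, Et3N, DMSO, 115 °C) would give 4-(1-butoxyethenyl)-2,3,6-trimethoxyphenol F8, and aqueous HCl would hydrolyse the enol ether to 6.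

Further compounds
F1 | step 7 | ethyl 3-(4-hydroxy-2,3,5-trimethoxyphenyl)-3-oxopropanoate | CCOC(=O)CC(=O)c1cc(OC)c(O)c(OC)c1OC
F2 | step 7 | 7-hydroxy-2-(4-hydroxy-2,3,5-trimethoxyphenyl)-5-methoxy-4H-chromen-4-one | COc1cc(O)cc2oc(-c3cc(OC)c(O)c(OC)c3OC)cc(=O)c12
F3 | step 5 | 6,6-diethoxy-1-(4-hydroxy-2,3,5-trimethoxyphenyl)heptane-1,3,5-trione | CCOC(C)(OCC)C(=O)CC(=O)CC(=O)c1cc(OC)c(O)c(OC)c1OC
F4 | step 5 | 2-acetyl-6-(4-hydroxy-2,3,5-trimethoxyphenyl)-4H-pyran-4-one | CC(=O)c1cc(=O)cc(-c2cc(OC)c(O)c(OC)c2OC)o1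
F5 | step 5 | 4,4,4-trifluoro-1-[6-(4-hydroxy-2,3,5-trimethoxyphenyl)-4-oxo-4H-pyran-2-yl]butane-1,3-dione | O=C(CC(=O)C(F)(F)F)c1cc(=O)cc(-c2cc(OC)c(O)c(OC)c2OC)o1
F6 | step 5 | 2-(2-diazoacetyl)-6-(4-hydroxy-2,3,5-trimethoxyphenyl)-4H-pyran-4-one | [N-]=[N+]=CC(=O)c1cc(=O)cc(-c2cc(OC)c(O)c(OC)c2OC)o1
F7 | step 2 | 4-bromo-2,3,6-trimethoxyphenol | COc1cc(Br)c(OC)c(OC)c1O
F8 | step 2 | 4-(1-butoxyethenyl)-2,3,6-trimethoxyphenol | CCCCOC(=C)c1cc(OC)c(O)c(OC)c1OC
A1 | direct plan | syringaldehyde (4-hydroxy-3,5-dimethoxybenzaldehyde) | COc1cc(C=O)cc(OC)c1O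
A2 | direct plan | 2-bromo-4-hydroxy-3,5-dimethoxybenzaldehyde | COc1cc(C=O)c(Br)c(OC)c1O
A3 | direct plan | 4-hydroxy-2,3,5-trimethoxybenzaldehyde | COc1cc(C=O)c(OC)c(OC)c1O
A4 | direct plan | 4-(benzyloxy)-2,3,5-trimethoxybenzaldehyde | COc1cc(C=O)c(OC)c(OC)c1OCc1ccccc1
A5 | direct plan | 1-[2-(benzyloxy)-6-hydroxy-4-methoxyphenyl]ethan-1-one | CC(=O)c1c(O)cc(OC)cc1OCc1ccccc1
A6 | direct plan | (E)-1-[2-(benzyloxy)-6-hydroxy-4-methoxyphenyl]-3-[4-(benzyloxy)-2,3,5-trimethoxyphenyl]prop-2-en-1-one | COc1cc(O)c(C(=O)/C=C/c2cc(OC)c(OCc3ccccc3)c(OC)c2OC)c(OCc2ccccc2)c1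
A7 | direct plan | 5-(benzyloxy)-2-[4-(benzyloxy)-2,3,5-trimethoxyphenyl]-7-methoxy-4H-chromen-4-one | COc1cc(OCc2ccccc2)c2c(=O)cc(-c3cc(OC)c(OCc4ccccc4)c(OC)c3OC)oc2c1
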